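## Retrosynthetic overview
- Ugonin G ⇐ its tetraacetate ⇐ 6‑geranylkaempferol (macarangin) tetraacetate. The key step is an enantioselective, proton‑initiated cation–olefin monocyclisation (C2''–C7'' bond, loss of H‑4''). It builds the cyclohexene ring and the only stereocentre on the finished skeleton.
- Macarangin tetraacetate ⇐ kaempferol 5‑O‑geranyl ether triacetate. An acid‑clay O‑5→C‑6 [1,3]‑geranyl shift fixes the 6‑ (not 8‑) regiochemistry.
- The ether ⇐ kaempferol 3,7,4'‑triacetate + geraniol (Mitsunobu at the only free, chelated 5‑OH) ⇐ kaempferol.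
- Ring order: rings A, C and B come intact with kaempferol. The cyclohexene ring is the only ring formed, and it is formed last (flavonol → 6‑geranylflavonol → cyclogeranylflavonol).

Assumption: bulk‑grade kaempferol is taken as a cheap commercial starting material; the (S)‑ligand in step 4 is chosen by analogy with known LBA cyclisations [(R)‑ligand → 5α‑H "normal" series, which maps onto (S) here], and the equally available antipode is used if the sense proves opposite.

## Route

Step 1
Reactants: 1 kaempferol (3,5,7,4'‑tetrahydroxyflavone)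
Product: 2 kaempferol 3,7,4'‑triacetate (5‑OH free)
Conditions: Ac2O (3.2 equiv), pyridine, 0 °C → rt, 3 h; crystallise
Reagents that add atoms: acetic anhydride, CC(=O)OC(C)=O
Why: Chemoselective O‑acylation, because the 5‑OH is held in a strong hydrogen bond to C4=O and reacts far more slowly than O‑3, O‑7 and O‑4', so three equivalents of anhydride leave it free.

Step 2
Reactants: 2 kaempferol 3,7,4'‑triacetate; 3 geraniol [(2E)‑3,7‑dimethylocta‑2,6‑dien‑1‑ol]
Product: 4 kaempferol 5‑O‑[(2E)‑geranyl] ether 3,7,4'‑triacetate
Conditions: PPh3 (1.5 equiv), DIAD (1.5 equiv), THF, 0 °C → rt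
Reagents that add atoms: none
Why: Mitsunobu etherification, in which the only free phenol (chelated 5‑OH, pKa about 11) displaces the activated primary allylic alcohol by SN2 under neutral conditions, so the aryl acetates and the E‑alkene are kept.

Step 3
Reactants: 4 kaempferol 5‑O‑geranyl ether 3,7,4'‑triacetate
Product: 6 macarangin tetraacetate (6‑[(2E)‑geranyl]kaempferol 3,5,7,4'‑tetraacetate), via 6‑geranylkaempferol 3,7,4'‑triacetate 5 (not isolated)
Conditions: montmorillonite K10 (dried), CH2Cl2, 0 °C, 1–2 h; filter; then Ac2O, pyridine, DMAP (cat.), rt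
Reagents that add atoms: acetic anhydride, CC(=O)OC(C)=O
Why: Solid‑acid [1,3]‑O→C allyl shift (known for geranyl ethers of o‑acylphenols), in which the ether oxygen peri to C4=O ionises to a tight geranyl cation/phenol pair that collapses at the adjacent C‑6 with retention of the E‑alkene, and DMAP‑catalysed acetylation then caps the freed 5‑OH before it can add to the side chain.

Step 4
Reactants: 6 macarangin tetraacetate
Product: 7 ugonin G tetraacetate (6‑{[(1R)‑2,6,6‑trimethylcyclohex‑2‑en‑1‑yl]methyl}kaempferol 3,5,7,4'‑tetraacetate)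
Conditions: SnCl4 (1.0 equiv), CH2Cl2, −78 °C, 15 min; then preformed LBA [(S)‑2‑(2‑fluorobenzyloxy)‑2'‑hydroxy‑1,1'‑binaphthyl (2.2 equiv, recovered) + SnCl4 (2.0 equiv), toluene], −78 °C, 48 h; sat. aq NaHCO3; recrystallise to ≥98% ee
Reagents that add atoms: none
Why: Proposed new method: the chiral Lewis‑acid‑assisted Brønsted acid protonates one face of the exposed terminal isopropylidene group while the chair‑folded chain closes C7''–C2'' in concert, so the ligand fixes the face of the internal E‑alkene and hence C‑1' as R; because both flanking oxygens are non‑nucleophilic aryl acetates and both ortho carbons are substituted, the tertiary cation can only lose a proton, preferentially the ring H‑4'' (Saytzeff) to give the endocyclic α‑alkene, and one sacrificial equivalent of SnCl4 masks the basic pyranone C=O so that it does not strip the LBA; the closest known reaction type is the enantioselective BINOL‑ether·SnCl4 biomimetic cyclisation of 2‑geranylphenols, geranyl aryl ethers and homogeranylarenes, where enantioenriched monocyclic olefins appear whenever the terminating nucleophile is slow.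

Step 5
Reactants: 7 ugonin G tetraacetate
Product: 8 ugonin G (6‑{[(1R)‑2,6,6‑trimethylcyclohex‑2‑en‑1‑yl]methyl}‑3,5,7,4'‑tetrahydroxyflavone)
Conditions: 7 M NH3 in MeOH, Ar, 0 °C → rt, 2 h; evaporate; short SiO2 column
Reagents that add atoms: none
Why: Ammonolysis of the aryl and enol acetates, an acid‑free global deprotection, so the alkene neither migrates nor is trapped by the freed 5‑/7‑OH as a hexahydroxanthene and the allylic stereocentre is untouched.

## Compound list
1 | kaempferol | O=c1c(O)c(-c2ccc(O)cc2)oc2cc(O)cc(O)c12 | starting material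
2 | kaempferol 3,7,4'‑triacetate | CC(=O)Oc1ccc(cc1)-c1oc2cc(OC(C)=O)cc(O)c2c(=O)c1OC(C)=O | intermediate
3 | geraniol | CC(C)=CCC/C(C)=C/CO | starting material
4 | kaempferol 5‑O‑(E)‑geranyl ether 3,7,4'‑triacetate | CC(C)=CCC/C(C)=C/COc1cc(OC(C)=O)cc2oc(-c3ccc(OC(C)=O)cc3)c(OC(C)=O)c(=O)c12 | intermediate
5 | 6‑(E)‑geranylkaempferol 3,7,4'‑triacetate | CC(C)=CCC/C(C)=C/Cc1c(OC(C)=O)cc2oc(-c3ccc(OC(C)=O)cc3)c(OC(C)=O)c(=O)c2c1O | intermediate (not isolated)
6 | macarangin tetraacetate | CC(C)=CCC/C(C)=C/Cc1c(OC(C)=O)cc2oc(-c3ccc(OC(C)=O)cc3)c(OC(C)=O)c(=O)c2c1OC(C)=O | intermediate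
7 | ugonin G tetraacetate, (1'R) | CC1=CCCC(C)(C)[C@H]1Cc1c(OC(C)=O)cc2oc(-c3ccc(OC(C)=O)cc3)c(OC(C)=O)c(=O)c2c1OC(C)=O | intermediate
8 | ugonin G, (1'R) | CC1=CCCC(C)(C)[C@H]1Cc1c(O)cc2oc(-c3ccc(O)cc3)c(O)c(=O)c2c1O | target

## Step count
Total step count: 5. Longest linear sequence: 5. The recoverable ligand of step 4 is made once from (S)‑BINOL and 2‑fluorobenzyl bromide and is not counted.

## Steps most likely to fail

**Step 4.** The risks are low ee, α/γ/β olefin mixtures, and the carbonyl groups buffering the acid. Fallback: set out from 6 and replace the proton by a soft iodonium ion. NIS and a stoichiometric chiral BINOL‑derived phosphoramidite (toluene, −40 °C) trigger the same chair‑like ring closure without any acid that the carbonyl groups could buffer. This gives 6‑{[(1S,5R)‑5‑iodo‑2,6,6‑trimethylcyclohex‑2‑en‑1‑yl]methyl}kaempferol tetraacetate F1, with iodine cis to the CH2Ar group. Radical deiodination [(Me3Si)3SiH, AIBN, toluene, 80 °C] then comes back to the route at 7.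

**Step 3.** The risks are simple ether cleavage, migration to C‑8, and chroman formation. Fallback: set out from 2 and fix the C‑6 bond by cross‑coupling instead of migration.
- Iodination ortho to the free 5‑OH (BnMe3N·ICl2, CaCO3, CH2Cl2–MeOH) gives 6‑iodokaempferol 3,7,4'‑triacetate F2.
- Ac2O/DMAP gives 6‑iodokaempferol tetraacetate F3.
- Stille coupling [Pd2(dba)3, AsPh3, DMF, 60 °C] with (E)‑geranyltributylstannane F4, made from commercial geranyl chloride and Bu3SnLi, comes back to the route at 6.

**Step 2.** The risks are a sluggish chelated phenol and acetyl scrambling. Fallback: set out from 2 and 3 and skip the ether altogether. Acidic‑alumina‑templated dehydrative ortho‑C‑geranylation (ClCH2CH2Cl, reflux) adsorbs the phenol and the allylic alcohol side by side and alkylates the carbon next to the free 5‑OH. This comes back to the route at 5, which is acetylated as in step 3.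

## Further compounds
F1 | step 4 | 6‑{[(1S,5R)‑5‑iodo‑2,6,6‑trimethylcyclohex‑2‑en‑1‑yl]methyl}kaempferol tetraacetate | CC1=CC[C@@H](I)C(C)(C)[C@H]1Cc1c(OC(C)=O)cc2oc(-c3ccc(OC(C)=O)cc3)c(OC(C)=O)c(=O)c2c1OC(C)=O
F2 | step 3 | 6‑iodokaempferol 3,7,4'‑triacetate | CC(=O)Oc1ccc(cc1)-c1oc2cc(OC(C)=O)c(I)c(O)c2c(=O)c1OC(C)=O
F3 | step 3 | 6‑iodokaempferol tetraacetate | CC(=O)Oc1ccc(cc1)-c1oc2cc(OC(C)=O)c(I)c(OC(C)=O)c2c(=O)c1OC(C)=O
F4 | step 3 | (E)‑geranyltributylstannane | CC(C)=CCC/C(C)=C/C[Sn](CCCC)(CCCC)CCCC
F0 | step 2 | none | none
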